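**Assumptions:** (S)-(+)-linalool is available at ≥95% ee, and the product ee equals the linalool ee. 4-Fluoro-3-methylphenol is commercial.

## Retrosynthetic overview
1. Sargachromenol ⇒ silyl-protected methyl ester (22), with the Me2C=CH terminus coming from a Wittig reaction on aldehyde 20.
2. The 2H-chromene ring (C3=C4) closes by RCM of an o-vinylaryl ether of (S)-linalool. The quaternary C–O stereocentre comes from (S)-linalool and is never touched, because the ether is made by SNAr on a fluorobenzaldehyde.
3. Both trisubstituted alkenes come from Claisen [3,3] rearrangements of allyl vinyl ethers. The first uses an isopropenyl carbinol and gives the C(Me)=CH alkene. The second uses a Baylis–Hillman carbinol and gives the C(CO2Me)=CH alkene with the natural geometry.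
4. Order: the acyclic aryl ether carries the two Claisens. The only new ring, the chromene, is closed at step 10 and is not heated afterwards.

## Forward route

**Step 1**
Reactants: 1 (4-fluoro-3-methylphenol), 2 (chlorotriisopropylsilane)
Product: 3 (triisopropyl(4-fluoro-3-methylphenoxy)silane)
Conditions: imidazole, DMF, rt
Reagents that add atoms: TIPSCl, CC(C)[Si](Cl)(C(C)C)C(C)C
Why: silylation masks the phenol so it survives the organolithium and alkoxide steps.

**Step 2**
Reactants: 3, 4 (N,N-dimethylformamide)
Product: 5 (2-fluoro-3-methyl-5-(triisopropylsilyloxy)benzaldehyde)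
Conditions: s-BuLi, TMEDA, THF, −78 °C; then DMF; NH4Cl
Reagents that add atoms: DMF, CN(C)C=O
Why: directed ortho-metalation goes ortho to fluorine, the only open site next to F and the strongest director on the ring. The bulky OTIPS group is a weak director, and formylation with DMF then gives the aldehyde.

**Step 3**
Reactants: 6 ((S)-(+)-linalool), 5
Product: 7 (2-{[(3S)-3,7-dimethylocta-1,6-dien-3-yl]oxy}-3-methyl-5-(TIPSO)benzaldehyde)
Conditions: NaH, DMF, 0 → 60 °C
Reagents that add atoms: none
Why: SNAr (addition–elimination) of the tertiary alkoxide at the C–F carbon, activated by the ortho-CHO. The carbinol C–O bond is never broken, so the (S) centre is retained.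

**Step 4**
Reactants: 7, 8 (methyltriphenylphosphonium bromide)
Product: 9 (styrene: 2-{[(3S)-3,7-dimethylocta-1,6-dien-3-yl]oxy}-3-methyl-5-(TIPSO)styrene)
Conditions: KOtBu, THF, 0 °C → rt
Reagents that add atoms: Ph3P=CH2 from C[P+](c1ccccc1)(c1ccccc1)c1ccccc1.[Br-] (adds CH2)
Why: Wittig methylenation converts the ArCHO into the vinyl partner needed for RCM.

**Step 5**
Reactants: 9, 10 (mCPBA), 11 (periodic acid)
Product: 12 ((4S)-4-[2-ethenyl-6-methyl-4-(TIPSO)phenoxy]-4-methylhex-5-enal)
Conditions: (i) mCPBA (1.0 equiv), NaHCO3, CH2Cl2, 0 °C; (ii) H5IO6, THF/Et2O, rt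
Reagents that add atoms: mCPBA, O=C(OO)c1cccc(Cl)c1; H5IO6 (water source for epoxide opening), O=I(O)(O)(O)(O)O
Why: Prilezhaev epoxidation is selective for the electron-rich trisubstituted alkene over the vinyl and styrene groups. Periodate then cleaves the resulting 1,2-diol (Malaprade cleavage), releasing acetone. The stereocentre is not involved.

**Step 6**
Reactants: 12, 13 (isopropenylmagnesium bromide)
Product: 14 ((3S)-3-[2-ethenyl-6-methyl-4-(TIPSO)phenoxy]-3,7-dimethylocta-1,7-dien-6-ol, mixture of C6 epimers)
Conditions: THF, −78 → 0 °C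
Reagents that add atoms: isopropenylMgBr, C=C(C)[Mg]Br
Why: Grignard 1,2-addition to the aliphatic aldehyde. The new carbinol centre is destroyed in step 7, so the epimer ratio does not matter.

**Step 7**
Reactants: 14, 15 (ethyl vinyl ether)
Product: 16 ((4E,8S)-8-[2-ethenyl-6-methyl-4-(TIPSO)phenoxy]-4,8-dimethyldeca-4,9-dienal)
Conditions: (i) Pd(OAc)2, 1,10-phenanthroline, EtOCH=CH2, CH2Cl2, rt; (ii) toluene, cat. Et3N, 140 °C, sealed tube
Reagents that add atoms: ethyl vinyl ether, C=COCC (supplies the CH2CHO arm)
Why: Pd(II)-catalysed transetherification gives the allyl vinyl ether, and a Claisen [3,3] rearrangement follows. The chair transition state with the alkyl group equatorial gives the E-trisubstituted C6=C7 alkene. The carbinol centre is destroyed and the linalool centre is untouched.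

**Step 8**
Reactants: 16, 17 (methyl acrylate)
Product: 18 (methyl (6E,10S)-3-hydroxy-6,10-dimethyl-2-methylidene-10-[aryloxy]dodeca-6,11-dienoate, epimeric at C3)
Conditions: DABCO, neat methyl acrylate, rt, 5–7 d
Reagents that add atoms: methyl acrylate, C=CC(=O)OC
Why: Morita–Baylis–Hillman reaction gives the 2-(1-hydroxyalkyl)acrylate. The new carbinol is again destroyed in the next step.

**Step 9**
Reactants: 18, 15 (ethyl vinyl ether)
Product: 19 (methyl (2Z,6E,10S)-10-[aryloxy]-6,10-dimethyl-2-(3-oxopropyl)dodeca-2,6,11-trienoate)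
Conditions: (i) Pd(OAc)2, 1,10-phenanthroline, EtOCH=CH2, CH2Cl2, rt; (ii) xylene, cat. Et3N, 140 °C, sealed tube
Reagents that add atoms: ethyl vinyl ether, C=COCC
Why: Claisen [3,3] rearrangement of the Baylis–Hillman vinyl ether. The chair transition state with the chain equatorial puts the chain trans to the new CH2CH2CHO arm and the CO2Me cis to the chain. This is the geometry of the target's acid alkene.

**Step 10**
Reactants: 19
Product: 20 (methyl (2Z,6E)-9-[(2S)-2,8-dimethyl-6-(TIPSO)-2H-chromen-2-yl]-6-methyl-2-(3-oxopropyl)nona-2,6-dienoate)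
Conditions: Grubbs II (5 mol%), CH2Cl2 (5 mM), 40 °C
Reagents that add atoms: none (ethylene is lost)
Why: ring-closing metathesis of the styrene and the vinyl group forms the chromene C3=C4 bond at low temperature. The quaternary centre is not involved, so it is not racemised.

**Step 11**
Reactants: 20, 21 (isopropyltriphenylphosphonium iodide)
Product: 22 (methyl ester of O-TIPS sargachromenol)
Conditions: KOtBu, THF, 0 °C; add 20 at −78 °C → rt
Reagents that add atoms: Ph3P=CMe2 from CC(C)[P+](c1ccccc1)(c1ccccc1)c1ccccc1.[I-] (adds =CMe2)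
Why: Wittig olefination of the aldehyde with the non-stabilised ylide gives the prenyl terminus. It has no E/Z issue, and the enoate and chromene are untouched.

**Step 12**
Reactants: 22
Product: 23 (O-TIPS sargachromenol, free acid)
Conditions: LiOH·H2O, THF/MeOH/H2O, 50 °C; then NaH2PO4 (pH ~4)
Reagents that add atoms: LiOH, [Li+].[OH-] (hydroxide oxygen ends up in the acid)
Why: saponification of the hindered methyl enoate; the silyl aryl ether, alkenes and chromene survive these basic conditions.

**Step 13**
Reactants: 23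
Product: 24 ((S)-sargachromenol)
Conditions: TBAF, THF, 0 °C → rt; NaH2PO4 workup
Reagents that add atoms: none
Why: fluoride cleaves the aryl Si–O bond to release the 6-OH; no other functionality is affected.

## Compound list
1 | 4-fluoro-3-methylphenol | Cc1cc(O)ccc1F | starting material
2 | chlorotriisopropylsilane | CC(C)[Si](Cl)(C(C)C)C(C)C | starting material
3 | triisopropyl(4-fluoro-3-methylphenoxy)silane | Cc1cc(O[Si](C(C)C)(C(C)C)C(C)C)ccc1F | intermediate
4 | N,N-dimethylformamide | CN(C)C=O | starting material
5 | 2-fluoro-3-methyl-5-(TIPSO)benzaldehyde | O=Cc1cc(O[Si](C(C)C)(C(C)C)C(C)C)cc(C)c1F | intermediate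
6 | (S)-(+)-linalool | C=C[C@@](C)(O)CCC=C(C)C | starting material
7 | (S)-linalyl aryl ether aldehyde | C=C[C@@](C)(Oc1c(C)cc(O[Si](C(C)C)(C(C)C)C(C)C)cc1C=O)CCC=C(C)C | intermediate
8 | methyltriphenylphosphonium bromide | C[P+](c1ccccc1)(c1ccccc1)c1ccccc1.[Br-] | starting material
9 | (S)-linalyl aryl ether styrene | C=C[C@@](C)(Oc1c(C)cc(O[Si](C(C)C)(C(C)C)C(C)C)cc1C=C)CCC=C(C)C | intermediate
10 | mCPBA | O=C(OO)c1cccc(Cl)c1 | starting material
11 | periodic acid | O=I(O)(O)(O)(O)O | starting material
12 | (4S)-hexenal aryl ether | C=C[C@@](C)(Oc1c(C)cc(O[Si](C(C)C)(C(C)C)C(C)C)cc1C=C)CCC=O | intermediate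
13 | isopropenylmagnesium bromide | C=C(C)[Mg]Br | starting material
14 | isopropenyl carbinol | C=C[C@@](C)(Oc1c(C)cc(O[Si](C(C)C)(C(C)C)C(C)C)cc1C=C)CCC(O)C(C)=C | intermediate
15 | ethyl vinyl ether | C=COCC | starting material
16 | Claisen aldehyde 1 | C=C[C@@](C)(Oc1c(C)cc(O[Si](C(C)C)(C(C)C)C(C)C)cc1C=C)CC/C=C(C)/CCC=O | intermediate
17 | methyl acrylate | C=CC(=O)OC | starting material
18 | Baylis–Hillman adduct | C=C[C@@](C)(Oc1c(C)cc(O[Si](C(C)C)(C(C)C)C(C)C)cc1C=C)CC/C=C(C)/CCC(O)C(=C)C(=O)OC | intermediate
19 | Claisen aldehyde 2 (enoate) | C=C[C@@](C)(Oc1c(C)cc(O[Si](C(C)C)(C(C)C)C(C)C)cc1C=C)CC/C=C(C)/CC/C=C(/CCC=O)C(=O)OC | intermediate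
20 | chromene aldehyde | O=CCC/C(C(=O)OC)=C/CC/C(C)=C/CC[C@@]1(C)C=Cc2cc(O[Si](C(C)C)(C(C)C)C(C)C)cc(C)c2O1 | intermediate
21 | isopropyltriphenylphosphonium iodide | CC(C)[P+](c1ccccc1)(c1ccccc1)c1ccccc1.[I-] | starting material
22 | O-TIPS sargachromenol methyl ester | CC(C)=CCC/C(=C/CC/C(C)=C/CC[C@@]1(C)C=Cc2cc(O[Si](C(C)C)(C(C)C)C(C)C)cc(C)c2O1)C(=O)OC | intermediate
23 | O-TIPS sargachromenol acid | CC(C)=CCC/C(=C/CC/C(C)=C/CC[C@@]1(C)C=Cc2cc(O[Si](C(C)C)(C(C)C)C(C)C)cc(C)c2O1)C(=O)O | intermediate
24 | (S)-sargachromenol | CC(C)=CCC/C(=C/CC/C(C)=C/CC[C@@]1(C)C=Cc2cc(O)cc(C)c2O1)C(=O)O | target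

**Total steps:** 13. **Longest linear sequence:** 13 (1 → 3 → 5 → 7 → 9 → 12 → 14 → 16 → 18 → 19 → 20 → 22 → 23 → 24). From linalool alone it is 11.

**Three steps most likely to fail:**
1. **Step 3 (SNAr).** The fluoride is flanked by CHO and Me, is deactivated by the para-OSi group, and the nucleophile is a tertiary alkoxide.
   - Fallback: change the bond-forming mode to Pd-catalysed C–O cross-coupling of (S)-linalool with the corresponding 2-bromo-3-methyl-5-(TIPSO)benzaldehyde, using an achiral bulky biarylphosphine ligand.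
2. **Steps 8–9 (Baylis–Hillman reaction on an aliphatic aldehyde, then Claisen).** The Baylis–Hillman step is slow, and the geometry of the Claisen product may erode.
   - Fallback: drop the Baylis–Hillman/Claisen pair and set the enoate by a Z-selective Ando HWE of aldehyde 16. The phosphonate would be an α-(4-methylpent-3-enyl) diarylphosphonoacetate. This also removes the need for step 11.
3. **Step 5 (chemoselective cleavage next to the styrene).** Epoxidation may not be fully selective for the prenyl alkene.
   - Fallback: close the ring first by RCM of 9, then oxidise the E-methyl of the prenyl group with SeO2/t-BuOOH (the chromene alkene has no allylic H). Brominate the resulting allylic alcohol and alkylate with lithium tert-butyl acetate to build the same CH2CH2CO2tBu arm. DIBAL then gives the aldehyde for steps 8–9.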